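**Strategy.** The tetramer is cut at the A–B and B–C interflavan bonds into the epicatechin-(4β→8)-epicatechin dimer (units C and D), a C8-bromo, C4-thio epicatechin (unit B) and a catechin-type C4 electrophile (unit A). Ring C of unit A (O1–C2–C3–C4–C4a–C8a) is reached from a 2,3-dihydrobenzofuran: an acyloin (α-ketol) shift moves C2 from the carbinol carbon to the formyl carbon of a 3-hydroxy-2-aryl-2,3-dihydrobenzofuran-3-carbaldehyde. The step exploits the C3 carbinol next to C4, the carbon bonded to the donor-rich ring A: the conjugated C4 aryl ketone is the thermodynamic sink. One operation enlarges the ring, sets C3 trans to C2 and arms C4; the precursor comes from (+)-catechin by a 1,2-aryl shift.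

Key step: step 13

Assumption: the 2,3-trans 3-O-sulfonate 11 ionises with participation of the ring-A carbon C4a (1,2-aryl shift through a phenonium ion), the behaviour expected for 2,3-trans-flavan-3-ol 3-O-sulfonates, whose C4–C4a bond is antiperiplanar to the leaving group. Flavan locants (O1, C2, C3, C4, C4a, C5 to C8, C8a) are used for all flavan units; Bn = benzyl.

**Units C and D**

Step 1
Reactants: 1 (−)-epicatechin
Product: 2 5,7,3',4'-tetra-O-benzyl-(−)-epicatechin
Conditions: BnBr (4.2 equiv), K2CO3, DMF, 0 °C to rt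
Reagents that add atoms: benzyl bromide, BrCc1ccccc1
Why: Williamson etherification benzylates the four phenols and leaves the less acidic secondary 3-OH free, so C2 and C3 are untouched.

Step 2
Reactants: 2 tetra-O-benzyl-(−)-epicatechin
Product: 3 4β-(2-ethoxyethoxy)-5,7,3',4'-tetra-O-benzyl-(−)-epicatechin
Conditions: DDQ (2 equiv), 2-ethoxyethanol (5 equiv), CH2Cl2, rt
Reagents that add atoms: 2-ethoxyethanol, CCOCCO
Why: DDQ benzylic oxidation removes hydride from C4 and the ring-A-stabilised cation is trapped by the alcohol on the face anti to the 3-OH, which gives the 4β ether (3,4-trans).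

Step 3
Reactants: 3 4β-(2-ethoxyethoxy)-tetra-O-benzylepicatechin and 2 tetra-O-benzyl-(−)-epicatechin (4 equiv, excess recovered)
Product: 4 octa-O-benzyl procyanidin B2 [tetra-O-benzylepicatechin-(4β→8)-tetra-O-benzylepicatechin]
Conditions: TMSOTf (0.2 equiv), CH2Cl2, −78 °C
Reagents that add atoms: none
Why: Lewis-acid ionisation of the C4 ether and Friedel–Crafts attack by C8 of 2 anti to the 3-OH forms the 4β→8 bond (3,4-trans), the excess of 2 holding back higher oligomers.

**Unit B**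

Step 4
Reactants: 2 tetra-O-benzyl-(−)-epicatechin
Product: 5 8-bromo-5,7,3',4'-tetra-O-benzyl-(−)-epicatechin
Conditions: NBS (1.0 equiv), CH2Cl2, −78 °C to 0 °C
Reagents that add atoms: N-bromosuccinimide, O=C1CCC(=O)N1Br
Why: Electrophilic aromatic bromination occurs at C8, the most nucleophilic ring-A position of benzylated flavan-3-ols, and leaves C6 as the only free ring-A carbon.

Step 5
Reactants: 5 8-bromo-tetra-O-benzyl-(−)-epicatechin
Product: 6 8-bromo-4β-(2-ethoxyethoxy)-5,7,3',4'-tetra-O-benzyl-(−)-epicatechin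
Conditions: DDQ (2 equiv), 2-ethoxyethanol (5 equiv), CH2Cl2, rt
Reagents that add atoms: 2-ethoxyethanol, CCOCCO
Why: The same DDQ benzylic oxidation as in step 2 functionalises C4 with capture anti to the 3-OH (4β).

Step 6
Reactants: 6 8-bromo-4β-(2-ethoxyethoxy)-tetra-O-benzylepicatechin
Product: 7 8-bromo-4β-(2,6-dimethylphenylthio)-5,7,3',4'-tetra-O-benzyl-(−)-epicatechin
Conditions: 2,6-dimethylbenzenethiol (1.5 equiv), BF3·OEt2 (0.3 equiv), CH2Cl2, −78 °C to −30 °C
Reagents that add atoms: 2,6-dimethylbenzenethiol, Cc1cccc(C)c1S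
Why: Lewis-acid thiolysis (SN1 exchange at C4, attack anti to the 3-OH) installs a 4β thioether that survives hard Lewis acids and is released later by thiophilic AgOTf (orthogonal activation).

**Unit A**

Step 7
Reactants: 8 (+)-catechin
Product: 9 5,7,3',4'-tetra-O-benzyl-(+)-catechin
Conditions: BnBr (4.2 equiv), K2CO3, DMF, 0 °C to rt
Reagents that add atoms: benzyl bromide, BrCc1ccccc1
Why: Williamson etherification of the four phenols leaves the 3-OH free and keeps the 2R,3S centers of the chiral-pool material.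

Step 8
Reactants: 9 tetra-O-benzyl-(+)-catechin
Product: 10 8-bromo-5,7,3',4'-tetra-O-benzyl-(+)-catechin
Conditions: NBS (1.0 equiv), CH2Cl2, −78 °C to 0 °C
Reagents that add atoms: N-bromosuccinimide, O=C1CCC(=O)N1Br
Why: Regioselective electrophilic bromination at C8 caps the position of ring A that would otherwise act as a nucleophile in the later cation couplings.

Step 9
Reactants: 10 8-bromo-tetra-O-benzyl-(+)-catechin
Product: 11 8-bromo-5,7,3',4'-tetra-O-benzyl-(+)-catechin 3-O-methanesulfonate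
Conditions: MsCl (1.5 equiv), Et3N, CH2Cl2, 0 °C
Reagents that add atoms: methanesulfonyl chloride, CS(=O)(=O)Cl
Why: O-Sulfonylation turns the 3-OH into a leaving group with retention, because no bond to C3 is broken.

Step 10
Reactants: 11 8-bromo-tetra-O-benzyl-(+)-catechin 3-O-methanesulfonate
Product: 12 [(2S,3R)-4,6-bis(benzyloxy)-2-(3,4-bis(benzyloxy)phenyl)-7-bromo-2,3-dihydrobenzofuran-3-yl]methanol (2,3-trans)
Conditions: 2,6-lutidine (2 equiv), H2O–1,4-dioxane (1:4), 80 °C
Reagents that add atoms: water, O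
Why: Solvolysis with anchimeric assistance: the C4–C4a bond, antiperiplanar to the equatorial mesylate, shifts to C3 with inversion (1,2-aryl shift of Wagner–Meerwein type) and water captures the primary carbon C4, which leaves C2 untouched and puts the hydroxymethyl group trans to the C2 aryl.

Step 11
Reactants: 12 2,3-trans-2-aryl-2,3-dihydrobenzofuran-3-ylmethanol
Product: 13 (2S,3S)-4,6-bis(benzyloxy)-2-[3,4-bis(benzyloxy)phenyl]-7-bromo-2,3-dihydrobenzofuran-3-carbaldehyde (2,3-trans)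
Conditions: Dess–Martin periodinane (1.3 equiv), CH2Cl2, 0 °C to rt
Reagents that add atoms: none
Why: Dess–Martin oxidation gives the aldehyde under non-basic conditions, so C2 is untouched and the epimerisable C3 rests in the trans arrangement.

Step 12
Reactants: 13 2,3-trans-2-aryl-2,3-dihydrobenzofuran-3-carbaldehyde
Product: 16 (2R,3S)-4,6-bis(benzyloxy)-2-[3,4-bis(benzyloxy)phenyl]-7-bromo-3-hydroxy-2,3-dihydrobenzofuran-3-carbaldehyde (3-OH trans to the C2 aryl), via silyl enol ether 14 (not isolated), via silyloxy aldehyde 15 (not isolated)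
Conditions: TMSOTf (1.3 equiv), Et3N, CH2Cl2, −20 °C; then dimethyldioxirane, acetone, −40 °C; then aq. citric acid, THF, 0 °C
Reagents that add atoms: dimethyldioxirane, CC1(C)OO1
Why: Rubottom oxidation, in which soft enolisation gives the silyl enol ether, dimethyldioxirane transfers oxygen to the face anti to the C2 aryl and silyl migration followed by mild hydrolysis gives the tertiary α-hydroxy aldehyde, whose carbinol configuration is not needed later.

Step 13
Reactants: 16 3-hydroxy-2-aryl-2,3-dihydrobenzofuran-3-carbaldehyde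
Product: 17 (2R,3R)-8-bromo-5,7,3',4'-tetra-O-benzyltaxifolin (2,3-trans-3-hydroxyflavan-4-one)
Conditions: Al(Ot-Bu)3 (0.3 equiv), toluene, 60 °C
Reagents that add atoms: none
Why: Exchange with Al(Ot-Bu)3 turns the tertiary carbinol into an O–Al alkoxide that also binds the formyl oxygen, and the bond between C2 and the carbinol carbon shifts to the formyl carbon (suprafacial 1,2-shift with retention at C2), so the old carbinol carbon becomes the C4 ketone and the old formyl carbon becomes C3 (α-ketol or acyloin rearrangement). The closest known reactions are the ring enlargements of 1-hydroxycycloalkanecarbaldehydes to 2-hydroxycycloalkanones and the Al(Ot-Bu)3-promoted D-homoannulation of 17-hydroxy-20-oxo steroids. Ring C (O1–C2–C3–C4–C4a–C8a) is closed not by a cyclisation but by enlargement of the five-membered ring through the new C2–C3 bond. The new stereocenter C3 is set trans to the C2 aryl by the five-membered O–Al–O chelate, which holds the C3–O bond in the plane of the new carbonyl (equatorial) in a half-chair with the C2 aryl equatorial, and the same trans isomer is the thermodynamic one. The step needs migration of C2 and not of C4a: alkoxide-driven shifts favour the benzylic, oxygen-bearing sp3 carbon, and a shift of C4a would give the 4-hydroxy-3-ketone, which drains by enediol tautomerism to the same conjugated aryl ketone. The aldehyde has no α-hydrogen and cannot enolise, and conjugation of the new C4 carbonyl with O1, O5 and O7 of ring A makes the shift irreversible.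

Step 14
Reactants: 17 8-bromo-tetra-O-benzyltaxifolin
Product: 18 (2R,3S,4R)-8-bromo-5,7,3',4'-tetra-O-benzylflavan-3,4-diol (2,3-trans-3,4-trans)
Conditions: NaBH4 (1.5 equiv), THF–EtOH, 0 °C
Reagents that add atoms: none
Why: Hydride reduction of the C4 ketone by axial attack should give mainly the all-equatorial diol, and the C4 configuration is erased in step 15 in any case.

**Assembly**

Step 15
Reactants: 18 8-bromo-tetra-O-benzylflavan-3,4-diol and 7 8-bromo-4β-(2,6-dimethylphenylthio)-tetra-O-benzylepicatechin (2.5 equiv, excess recovered)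
Product: 19 [8-bromo-tetra-O-benzylcatechin]-(4α→6)-[8-bromo-4β-(2,6-dimethylphenylthio)-tetra-O-benzylepicatechin]
Conditions: Yb(OTf)3 (0.2 equiv), 4 Å molecular sieves, CH2Cl2, 0 °C to rt
Reagents that add atoms: none
Why: Lewis-acid ionisation of the C4–OH with loss of water gives the ring-A-stabilised C4 cation, which C6 of 7 (C8 is blocked by bromine) attacks anti to the 3-OH in a Friedel–Crafts reaction to form the 4α→6 bond (3,4-trans), the thioether of 7 staying inert to the hard Lewis acid.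

Step 16
Reactants: 19 dibromo 4-thio catechin–epicatechin dimer and 4 octa-O-benzyl procyanidin B2 (3 equiv, excess recovered)
Product: 20 hexadeca-O-benzyl-8,8-dibromo (units A and B) derivative of the target
Conditions: AgOTf (1.2 equiv), 2,6-di-tert-butyl-4-methylpyridine, 4 Å molecular sieves, CH2Cl2, −78 °C to −20 °C
Reagents that add atoms: none
Why: AgOTf, a thiophilic salt, ionises the C4–S bond of unit B and the free C8 of the top unit of 4 attacks the cation anti to the 3-OH (4β→8, 3,4-trans) in a Friedel–Crafts reaction, while bromine blocks both C8 positions of 19 and the excess of 4 outcompetes its less reactive free C6.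

Step 17
Reactants: 20 hexadeca-O-benzyl dibromo tetramer
Product: 21 CNP0228086.1
Conditions: H2 (1 atm), Pd(OH)2/C, Et3N (2.2 equiv), THF–MeOH–H2O, rt
Reagents that add atoms: none
Why: Catalytic hydrogenolysis cleaves the sixteen benzyl ethers and the two aryl C–Br bonds without touching the interflavan bonds or any stereocenter.

**Compound list**

1 | (−)-epicatechin, (2R,3R)-2-(3,4-dihydroxyphenyl)chromane-3,5,7-triol | c1c(O)cc(O)c2c1O[C@H](c8ccc(O)c(O)c8)[C@H](O)C2 | starting material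
2 | 5,7,3',4'-tetra-O-benzyl-(−)-epicatechin | c1c(OCc9ccccc9)cc(OCc9ccccc9)c2c1O[C@H](c8ccc(OCc9ccccc9)c(OCc9ccccc9)c8)[C@H](O)C2 | intermediate
3 | 4β-(2-ethoxyethoxy)-5,7,3',4'-tetra-O-benzyl-(−)-epicatechin (2,3-cis, 3,4-trans) | c1c(OCc9ccccc9)cc(OCc9ccccc9)c2c1O[C@H](c8ccc(OCc9ccccc9)c(OCc9ccccc9)c8)[C@H](O)[C@H]2OCCOCC | intermediate
4 | octa-O-benzyl procyanidin B2, tetra-O-benzylepicatechin-(4β→8)-tetra-O-benzylepicatechin | c1c(OCc9ccccc9)cc(OCc9ccccc9)c2c1O[C@H](c8ccc(OCc9ccccc9)c(OCc9ccccc9)c8)[C@H](O)[C@H]2c3c(OCc9ccccc9)cc(OCc9ccccc9)c4c3O[C@H](c8ccc(OCc9ccccc9)c(OCc9ccccc9)c8)[C@H](O)C4 | intermediate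
5 | 8-bromo-5,7,3',4'-tetra-O-benzyl-(−)-epicatechin | Brc1c(OCc9ccccc9)cc(OCc9ccccc9)c2c1O[C@H](c8ccc(OCc9ccccc9)c(OCc9ccccc9)c8)[C@H](O)C2 | intermediate
6 | 8-bromo-4β-(2-ethoxyethoxy)-5,7,3',4'-tetra-O-benzyl-(−)-epicatechin | Brc1c(OCc9ccccc9)cc(OCc9ccccc9)c2c1O[C@H](c8ccc(OCc9ccccc9)c(OCc9ccccc9)c8)[C@H](O)[C@H]2OCCOCC | intermediate
7 | 8-bromo-4β-(2,6-dimethylphenylthio)-5,7,3',4'-tetra-O-benzyl-(−)-epicatechin | Brc1c(OCc9ccccc9)cc(OCc9ccccc9)c2c1O[C@H](c8ccc(OCc9ccccc9)c(OCc9ccccc9)c8)[C@H](O)[C@H]2Sc3c(C)cccc3C | intermediate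
8 | (+)-catechin, (2R,3S)-2-(3,4-dihydroxyphenyl)chromane-3,5,7-triol | c1c(O)cc(O)c2c1O[C@H](c8ccc(O)c(O)c8)[C@@H](O)C2 | starting material
9 | 5,7,3',4'-tetra-O-benzyl-(+)-catechin | c1c(OCc9ccccc9)cc(OCc9ccccc9)c2c1O[C@H](c8ccc(OCc9ccccc9)c(OCc9ccccc9)c8)[C@@H](O)C2 | intermediate
10 | 8-bromo-5,7,3',4'-tetra-O-benzyl-(+)-catechin | Brc1c(OCc9ccccc9)cc(OCc9ccccc9)c2c1O[C@H](c8ccc(OCc9ccccc9)c(OCc9ccccc9)c8)[C@@H](O)C2 | intermediate
11 | 8-bromo-5,7,3',4'-tetra-O-benzyl-(+)-catechin 3-O-methanesulfonate | Brc1c(OCc9ccccc9)cc(OCc9ccccc9)c2c1O[C@H](c8ccc(OCc9ccccc9)c(OCc9ccccc9)c8)[C@@H](OS(C)(=O)=O)C2 | intermediate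
12 | [(2S,3R)-4,6-bis(benzyloxy)-2-(3,4-bis(benzyloxy)phenyl)-7-bromo-2,3-dihydrobenzofuran-3-yl]methanol (2,3-trans) | Brc1c(OCc9ccccc9)cc(OCc9ccccc9)c2c1O[C@H](c8ccc(OCc9ccccc9)c(OCc9ccccc9)c8)[C@H]2CO | intermediate
13 | (2S,3S)-4,6-bis(benzyloxy)-2-[3,4-bis(benzyloxy)phenyl]-7-bromo-2,3-dihydrobenzofuran-3-carbaldehyde (2,3-trans) | Brc1c(OCc9ccccc9)cc(OCc9ccccc9)c2c1O[C@H](c8ccc(OCc9ccccc9)c(OCc9ccccc9)c8)[C@H]2C=O | intermediate
14 | trimethylsilyl (Z)-enol ether of 13 (C2 as in 13, silyloxy group cis to C2) | Brc1c(OCc9ccccc9)cc(OCc9ccccc9)c2c1O[C@H](c8ccc(OCc9ccccc9)c(OCc9ccccc9)c8)/C2=C\O[Si](C)(C)C | intermediate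
15 | (2R,3S)-4,6-bis(benzyloxy)-2-[3,4-bis(benzyloxy)phenyl]-7-bromo-3-(trimethylsilyloxy)-2,3-dihydrobenzofuran-3-carbaldehyde (silyloxy trans to the C2 aryl) | Brc1c(OCc9ccccc9)cc(OCc9ccccc9)c2c1O[C@H](c8ccc(OCc9ccccc9)c(OCc9ccccc9)c8)[C@]2(O[Si](C)(C)C)C=O | intermediate
16 | (2R,3S)-4,6-bis(benzyloxy)-2-[3,4-bis(benzyloxy)phenyl]-7-bromo-3-hydroxy-2,3-dihydrobenzofuran-3-carbaldehyde (3-OH trans to the C2 aryl) | Brc1c(OCc9ccccc9)cc(OCc9ccccc9)c2c1O[C@H](c8ccc(OCc9ccccc9)c(OCc9ccccc9)c8)[C@]2(O)C=O | intermediate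
17 | (2R,3R)-8-bromo-5,7,3',4'-tetra-O-benzyltaxifolin (2,3-trans) | Brc1c(OCc9ccccc9)cc(OCc9ccccc9)c2c1O[C@H](c8ccc(OCc9ccccc9)c(OCc9ccccc9)c8)[C@@H](O)C2=O | intermediate
18 | (2R,3S,4R)-8-bromo-5,7,3',4'-tetra-O-benzylflavan-3,4-diol (2,3-trans-3,4-trans) | Brc1c(OCc9ccccc9)cc(OCc9ccccc9)c2c1O[C@H](c8ccc(OCc9ccccc9)c(OCc9ccccc9)c8)[C@@H](O)[C@@H]2O | intermediate
19 | [8-bromo-tetra-O-benzylcatechin]-(4α→6)-[8-bromo-4β-(2,6-dimethylphenylthio)-tetra-O-benzylepicatechin] | Brc1c(OCc9ccccc9)cc(OCc9ccccc9)c2c1O[C@H](c8ccc(OCc9ccccc9)c(OCc9ccccc9)c8)[C@@H](O)[C@@H]2c3c(OCc9ccccc9)c(Br)c4c(c3OCc9ccccc9)[C@H](Sc5c(C)cccc5C)[C@@H](O)[C@@H](c8ccc(OCc9ccccc9)c(OCc9ccccc9)c8)O4 | intermediate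
20 | hexadeca-O-benzyl tetramer with bromine at C8 of units A and B | Brc1c(OCc9ccccc9)cc(OCc9ccccc9)c2c1O[C@H](c8ccc(OCc9ccccc9)c(OCc9ccccc9)c8)[C@@H](O)[C@@H]2c3c(OCc9ccccc9)c(Br)c4c(c3OCc9ccccc9)[C@H](c5c(OCc9ccccc9)cc(OCc9ccccc9)c6c5O[C@H](c8ccc(OCc9ccccc9)c(OCc9ccccc9)c8)[C@H](O)[C@H]6c5c(OCc9ccccc9)cc(OCc9ccccc9)c6c5O[C@H](c8ccc(OCc9ccccc9)c(OCc9ccccc9)c8)[C@H](O)C6)[C@@H](O)[C@@H](c8ccc(OCc9ccccc9)c(OCc9ccccc9)c8)O4 | intermediate
21 | CNP0228086.1 | Oc1cc(O)c2c(c1)O[C@H](c1ccc(O)c(O)c1)[C@@H](O)[C@@H]2c1c(O)cc2c(c1O)[C@H](c1c(O)cc(O)c3c1O[C@H](c1ccc(O)c(O)c1)[C@H](O)[C@H]3c1c(O)cc(O)c3c1O[C@H](c1ccc(O)c(O)c1)[C@H](O)C3)[C@@H](O)[C@@H](c1ccc(O)c(O)c1)O2 | target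

**Counts**

Total step count: 17. Longest linear sequence: 11 steps (steps 7 to 17, from (+)-catechin).

**Steps most likely to fail**

1. Step 13 (key step). What may go wrong: migration of the ring-A carbon instead of C2, loss of configuration at C2 or C3 by enolisation or by β-elimination of the phenoxide under the alkoxide, or dehydration to the aromatic benzofuran. Fallback: the shift is run on a silyl-protected carbinol as a Lewis-acid (pull only) acyloin rearrangement with no alkoxide present. It sets out from 13. TBSOTf and Et3N give the tert-butyldimethylsilyl (Z)-enol ether F1. Dimethyldioxirane then gives the isolable α-silyloxy aldehyde F2. Me2AlCl in CH2Cl2 at −78 °C promotes the 1,2-shift of C2 to the 3-O-silyl ketone F3. Bu4NF buffered with AcOH removes the silyl group and the sequence comes back to the route at 17.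

2. Step 10. What may go wrong: participation of O1 instead of ring A, capture of the bridged ion at C3 with return to the six-membered ring, or elimination to flavenes. Fallback: the ring contraction is done oxidatively on the alkene. It sets out from 11. DBU in toluene effects anti elimination through the diaxial conformer to the flav-3-ene F4. PhI(OH)OTs in MeOH with trimethyl orthoformate then brings about the oxidative 1,2-aryl shift known for 2H-chromenes and 1,2-dihydronaphthalenes to the trans dimethyl acetal F5. Mild aqueous acid hydrolysis comes back to the route at 13.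

3. Step 15. What may go wrong: poor facial selectivity at C4 (capture from the 4β face) and slow attack by the hindered C6 of 7, which allows self-condensation of the diol. Fallback: neighbouring-group control by a 3-O-acyl group. It sets out from 18. Ac2O and pyridine give the 3,4-di-O-acetate F6. TMSOTf-catalysed coupling with 7 then proceeds through the acetoxy-bridged C3–C4 cation, which can only be opened trans, to the 3-O-acetyl dimer F7. K2CO3 in MeOH removes the acetate and the sequence comes back to the route at 19.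

Further compounds
F1 | step 13 | tert-butyldimethylsilyl (Z)-enol ether of 13 | Brc1c(OCc9ccccc9)cc(OCc9ccccc9)c2c1O[C@H](c8ccc(OCc9ccccc9)c(OCc9ccccc9)c8)/C2=C\O[Si](C)(C)C(C)(C)C
F2 | step 13 | O-tert-butyldimethylsilyl ether of 16 | Brc1c(OCc9ccccc9)cc(OCc9ccccc9)c2c1O[C@H](c8ccc(OCc9ccccc9)c(OCc9ccccc9)c8)[C@]2(O[Si](C)(C)C(C)(C)C)C=O
F3 | step 13 | 3-O-tert-butyldimethylsilyl ether of 17 (2,3-trans) | Brc1c(OCc9ccccc9)cc(OCc9ccccc9)c2c1O[C@H](c8ccc(OCc9ccccc9)c(OCc9ccccc9)c8)[C@@H](O[Si](C)(C)C(C)(C)C)C2=O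
F4 | step 10 | (2S)-5,7-bis(benzyloxy)-2-[3,4-bis(benzyloxy)phenyl]-8-bromo-2H-chromene (C2 as in 11) | Brc1c(OCc9ccccc9)cc(OCc9ccccc9)c2c1O[C@H](c8ccc(OCc9ccccc9)c(OCc9ccccc9)c8)C=C2
F5 | step 10 | dimethyl acetal of 13 (2,3-trans) | Brc1c(OCc9ccccc9)cc(OCc9ccccc9)c2c1O[C@H](c8ccc(OCc9ccccc9)c(OCc9ccccc9)c8)[C@H]2C(OC)OC
F6 | step 15 | 3,4-di-O-acetate of 18 | Brc1c(OCc9ccccc9)cc(OCc9ccccc9)c2c1O[C@H](c8ccc(OCc9ccccc9)c(OCc9ccccc9)c8)[C@@H](OC(C)=O)[C@@H]2OC(C)=O
F7 | step 15 | 3-O-acetate (unit A) of 19 | Brc1c(OCc9ccccc9)cc(OCc9ccccc9)c2c1O[C@H](c8ccc(OCc9ccccc9)c(OCc9ccccc9)c8)[C@@H](OC(C)=O)[C@@H]2c3c(OCc9ccccc9)c(Br)c4c(c3OCc9ccccc9)[C@H](Sc5c(C)cccc5C)[C@@H](O)[C@@H](c8ccc(OCc9ccccc9)c(OCc9ccccc9)c8)O4
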